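(All runs are calculated for an exercise; the scatter is artificial.)

Across the earlier runs one product holds still: the fraction of Z left, times the Z charged. The north-west run ends at 14.4% of 0.80 M, the north run at 14.9% of 0.80 M, the north-east run at 9.8% of 1.2 M. Their mean, read with the scatter of the readings, is 0.117 M: the floor of Z, the equilibrium monomer concentration. The north-west run already reads 16.0% at 0.667 h, so that run stands near its floor from its first reading.

common to all: G 0.78 mol%
- north-west: Z 0.80 M; X 0.027 M; run made earlier
- north: Z 0.80 M; X 0.060 M; run made earlier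
- north-east: Z 1.2 M; X 0.040 M; run made earlier
- flask: Z 0.80 M; X 0.0400 M; time 5.0 h

| run | time / h | L / % | Z / % |
|---|---|---|---|
| north-west | 0.667 | 84.1 | 16.0 |
| north-west | 1.33 | 82.2 | 14.7 |
| north-west | 2.00 | 82.3 | 16.2 |
| north-west | 2.50 | 80.8 | 14.7 |
| north-west | 3.00 | 82.2 | 14.3 |
| north-west | 4.00 | 81.4 | 14.4 |
| north | 0.667 | 82.8 | 15.8 |
| north | 1.33 | 82.2 | 13.1 |
| north | 2.00 | 80.2 | 14.9 |
| north | 2.50 | 78.2 | 15.9 |
| north | 3.00 | 80.1 | 14.4 |
| north | 4.00 | 77.2 | 14.9 |
| north-east | 0.333 | 86.8 | 13.0 |
| north-east | 1.00 | 88.3 | 10.6 |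
| north-east | 2.00 | 89.0 | 9.8 |
| north-east | 3.00 | 88.2 | 9.5 |
| north-east | 4.00 | 87.5 | 9.8 |

(readings scatter by 1 percentage point)

- the average divides the monomer in chains by the number of chains begun, living and dead together
- the earlier runs were read with a standard deviation of 1 percentage point
- what may be going on: X + Z -> D; L + J -> Z + J; Z + G -> J + L; Z -> E; 2 G -> Q; Z + J -> L + J
- the earlier runs do not show the number of chains; that part of a forecast is a guess

- average number of monomer units in a chain (chains begun, living or dead) at 5.0 h
- part of the Z that has reacted at 5.0 h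

Turned round, a fraction of Z left of one asks, in this reckoning, for a charge of Z down at the floor. This flask stands far from that: its charge is 6.82 times the floor. My reckoning joins that end to large charges, where the fraction left goes as one over the charge, and so takes floor over charge as the fraction left, at the loading of G of these runs. For this flask that gives 14.7% of the Z charged, so my reckoning gives c = 85.3%. The dp stays a guess, since the runs do not show the number of chains.

The forecast reads 115 and 85.3%, with the floor “reached within the first hour”.

The flask gives 101 and 85.7%. At 50.0 h it still stands at 85.7%, while L has come down to 44.1%. Floor over charge, which has no time in it, still reads 14.7% there, beside the 14.3% of Z in the flask at that time.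

    X + Z → D (k = 1.50 M⁻¹ h⁻¹)
    L + J → Z + J, rate k2*[J] as long as [L] is above zero (k = 150 h⁻¹)
    Z + G → J + L (k = 21.0 M⁻¹ h⁻¹)
    Z → E (k = 0.0500 h⁻¹)
    2 G → Q (k = 30.0 M⁻¹ h⁻¹)
    Z + J → L + J, rate k6*[J]*[Z] (k = 1300 M⁻¹ h⁻¹)

For a neighbour flask with 0.20 M of Z charged, floor over charge gives 58.5% of the Z left, so c = 41.5%. Computed, that neighbour holds 55.5% of its Z and gives c = 44.5%.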